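**Plan**
Retrosynthetic cuts: the ArO–Si bond; O1–C2 and C3–C4 of pyran ring B, leading back to a C4 aldehyde on C4a and a 2-methylpropenyl nucleophile; the C7 O–prenyl bond; C4a–C5 of ring A; and finally C5–C6 and C7–C8, which open the chain.
Enabling feature: ring A (C4a, C5, C6, C7, C8, C8a, 2H-chromene numbering) has oxygen on C7 and C8a, meta to each other, and carbon on the adjacent C4a (C4) and C5 (arylethyl arm). This is the pattern of a 6-alkylresorcylate, that is, of a folded 3,5,7-trioxo acid whose carboxyl carbon is C4.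
Forward, chain assembly: the dioxinone dienolate is acylated with acetyl chloride (C7–C8), and the keto-dioxinone dianion is acylated with the arylpropanoic Weinreb amide (C5–C6). Ring A then closes by aldol aromatisation while the dioxinone survives as a temporary ring.
Forward, completion: O-prenylation at C7, reduction of the dioxinone to the salicylaldehyde, alkenyl Grignard addition (C3–C4), closure of ring B through an o-quinone methide and oxa-6π electrocyclisation (O1–C2), and desilylation.
Stereochemistry: the target has no stereocentre. C3=C4 is cis because it lies in six-membered ring B, and the prenyl alkene carries two identical methyl groups.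

Key step: step 5

Remark: the amide bases and the alkenyl Grignard reagent are taken as commercial solutions. Transient intermediates that carry a stereocentre form as racemates or diastereomer mixtures and lose these centres within the same step, so their SMILES carry no configuration.

Step 1
Reactants: 1 3-(4-hydroxyphenyl)propanoic acid
Product: 2 3-(4-hydroxyphenyl)-N-methoxy-N-methylpropanamide
Conditions: MeNH(OMe)·HCl, EDC·HCl, Et3N (2.2 equiv), CH2Cl2/DMF, 0 °C → rt
Reagents that add atoms: N,O-dimethylhydroxylamine hydrochloride, CNOC.Cl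
Why: Carbodiimide-mediated amide coupling gives the Weinreb amide, the amine capturing the activated acid much faster than the free phenol does, as is routine for unprotected tyrosine-type substrates.

Step 2
Reactants: 2 3-(4-hydroxyphenyl)-N-methoxy-N-methylpropanamide
Product: 3 N-methoxy-N-methyl-3-[4-(triisopropylsilyloxy)phenyl]propanamide
Conditions: iPr3SiCl, imidazole, DMF, rt
Reagents that add atoms: triisopropylsilyl chloride, CC(C)[Si](Cl)(C(C)C)C(C)C
Why: Imidazole-promoted O-silylation of a phenol is routine, and the bulky triisopropylsilyl ether is chosen because it should withstand the amide bases, Et3N, K2CO3, hydride and Grignard reagent that follow yet fall to fluoride without harm to the two alkenes of the target.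

Step 3
Reactants: 4 2,2,6-trimethyl-4H-1,3-dioxin-4-one; 5 acetyl chloride
Product: 7 2,2-dimethyl-6-(2-oxopropyl)-4H-1,3-dioxin-4-one, via lithium dienolate 6 (not isolated)
Conditions: 4 (2 equiv), LiN(SiMe3)2 (2 equiv), THF, −78 °C; 5 (1 equiv), −78 → −20 °C; 1 M aq HCl
Reagents that add atoms: none
Why: Kinetic γ-deprotonation gives the cross-conjugated dienolate 6, whose C-acylation at the exocyclic γ-carbon (vinylogous Claisen acylation, forming the future C7–C8 bond) is the standard entry to keto-dioxinones, the second equivalent of 6 serving to absorb the acidic proton of 7.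

Step 4
Reactants: 7 2,2-dimethyl-6-(2-oxopropyl)-4H-1,3-dioxin-4-one; 3 N-methoxy-N-methyl-3-[4-(triisopropylsilyloxy)phenyl]propanamide
Product: 9 2,2-dimethyl-6-{2,4-dioxo-6-[4-(triisopropylsilyloxy)phenyl]hexyl}-4H-1,3-dioxin-4-one, via dilithium dianion 8 (not isolated)
Conditions: 7, LiN(iPr)2 (2.1 equiv per 7), THF, −78 → −40 °C; 3, −78 → 0 °C; cold 1 M aq HCl; rapid filtration through silica
Reagents that add atoms: none
Why: Dianion Claisen acylation, in which the last-formed carbanion at the terminal methyl of 8 is the more reactive site and attacks the Weinreb amide to form the future C5–C6 bond, while an N-methoxy-N-methyl amide gives up its ketone only on quench, so neither over-addition nor self-quenching of 8 by the acidic 1,3-diketone should interfere.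

Step 5
Reactants: 9 2,2-dimethyl-6-{2,4-dioxo-6-[4-(triisopropylsilyloxy)phenyl]hexyl}-4H-1,3-dioxin-4-one
Product: 11 7-hydroxy-2,2-dimethyl-5-{2-[4-(triisopropylsilyloxy)phenyl]ethyl}-4H-1,3-benzodioxin-4-one, via cyclic aldol adduct 10 (not isolated)
Conditions: Et3N (5 equiv), CH2Cl2, rt; wash with 1 M aq HCl
Reagents that add atoms: none
Why: Et3N reversibly removes a proton from the doubly activated C1' methylene beside the dioxinone, and the extended dienolate is nucleophilic at ring carbon C5, which adds to the C4' ketone bearing the arylethyl arm to forge the future C4a–C5 bond and give aldol 10. The closest known reaction is the biomimetic aldol aromatisation of diketo-dioxinones to isopropylidene-protected resorcylates, the laboratory counterpart of orsellinate-type polyketide folding, which is established for side chains ending in a 2-arylethyl ketone. Ring A closes in the 6-(enolexo)-exo-trig mode, because the enolate C4=C5 bond is exocyclic to the forming ring and the carbonyl oxygen ends up outside it. E1cB loss of water across C4a–C5 and enolisation of the remaining C2' ketone (the future C7–OH) then make the process irreversible, so the two transient stereocentres of 10 are erased and none needs control. The required selectivity for aldol over Claisen closure is built into 9: the ester carbonyl C4 and the side chain sit trans across the dioxinone C5=C6 bond, so the C3' carbanion cannot reach C4, and every other carbon–carbonyl pairing would give a four-membered ring. At room temperature the acetonide is not lost by retro-[4+2], so it keeps the C8a oxygen tied to the carboxyl carbon and leaves the C7 hydroxyl as the only free phenol for step 6.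

Step 6
Reactants: 11 7-hydroxy-2,2-dimethyl-5-{2-[4-(triisopropylsilyloxy)phenyl]ethyl}-4H-1,3-benzodioxin-4-one; 12 1-bromo-3-methylbut-2-ene (prenyl bromide)
Product: 13 2,2-dimethyl-7-(3-methylbut-2-enyloxy)-5-{2-[4-(triisopropylsilyloxy)phenyl]ethyl}-4H-1,3-benzodioxin-4-one
Conditions: K2CO3, 12 (1.2 equiv), acetone, rt → 45 °C
Reagents that add atoms: none
Why: Williamson etherification (SN2) of the only free phenol, which is acidified by the para carbonyl group, and the weak base in acetone favours O- over C-allylation and spares both the aryl silyl ether and the dioxinone ring.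

Step 7
Reactants: 13 2,2-dimethyl-7-(3-methylbut-2-enyloxy)-5-{2-[4-(triisopropylsilyloxy)phenyl]ethyl}-4H-1,3-benzodioxin-4-one
Product: 15 2-hydroxy-4-(3-methylbut-2-enyloxy)-6-{2-[4-(triisopropylsilyloxy)phenyl]ethyl}benzaldehyde, via aluminium hemiacetal 14 (not isolated)
Conditions: iBu2AlH (1.5 equiv), CH2Cl2, −78 °C; aq KNaC4H4O6 (potassium sodium tartrate), rt
Reagents that add atoms: none
Why: Partial hydride reduction of a 2,2-dimethyl-1,3-benzodioxin-4-one is a known route to salicylaldehydes, in which one hydride transfer gives 14, which persists at −78 °C, and aqueous work-up collapses hemiacetal and ketal together, expelling acetone and unveiling the C4 aldehyde beside the C8a phenol.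

Step 8
Reactants: 15 2-hydroxy-4-(3-methylbut-2-enyloxy)-6-{2-[4-(triisopropylsilyloxy)phenyl]ethyl}benzaldehyde; 16 2-methylprop-1-enylmagnesium bromide
Product: 19 triisopropyl(4-{2-[2,2-dimethyl-7-(3-methylbut-2-enyloxy)-2H-chromen-5-yl]ethyl}phenoxy)silane, via allylic alcohol 17 (not isolated), via o-quinone methide 18 (not isolated)
Conditions: 16 (3 equiv, 0.5 M in THF), THF, 0 °C → rt; sat. aq NH4Cl; crude 17, PPTS (10 mol %), CH2Cl2, rt (telescoped, no purification of 17)
Reagents that add atoms: none
Why: Grignard 1,2-addition (one equivalent is spent on the phenol) forms C3–C4, and the doubly activated benzylic-allylic alcohol 17, whose racemic carbinol centre is lost at once, dehydrates under mild acid to o-quinone methide 18, in which the C5 arm pushes the alkenyl group to the oxygen side, as the oxa-6π electrocyclisation that forms O1–C2 and closes ring B requires.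

Step 9
Reactants: 19 triisopropyl(4-{2-[2,2-dimethyl-7-(3-methylbut-2-enyloxy)-2H-chromen-5-yl]ethyl}phenoxy)silane
Product: 20 4-{2-[2,2-dimethyl-7-(3-methylbut-2-enyloxy)-2H-chromen-5-yl]ethyl}phenol (CNP0337021.0)
Conditions: Bu4NF (1.2 equiv), AcOH (1.2 equiv), THF, 0 °C → rt
Reagents that add atoms: none
Why: Fluoride-driven cleavage of the aryl silyl ether (strong Si–F bond, good phenoxide leaving group) is fast and chemoselective, and the acetic acid buffer delivers the phenol directly while the allyl aryl ether and the chromene alkene remain untouched.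

**Compound list**
1 | 3-(4-hydroxyphenyl)propanoic acid | O=C(O)CCc1ccc(O)cc1 | starting material
2 | 3-(4-hydroxyphenyl)-N-methoxy-N-methylpropanamide | CON(C)C(=O)CCc1ccc(O)cc1 | intermediate
3 | N-methoxy-N-methyl-3-[4-(triisopropylsilyloxy)phenyl]propanamide | CON(C)C(=O)CCc1ccc(O[Si](C(C)C)(C(C)C)C(C)C)cc1 | intermediate
4 | 2,2,6-trimethyl-4H-1,3-dioxin-4-one | CC1=CC(=O)OC(C)(C)O1 | starting material
5 | acetyl chloride | CC(Cl)=O | starting material
6 | lithium 2,2-dimethyl-6-methylidene-1,3-dioxin-4-olate (dienolate of 4, formed in the flask) | [Li+].C=C1C=C([O-])OC(C)(C)O1 | intermediate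
7 | 2,2-dimethyl-6-(2-oxopropyl)-4H-1,3-dioxin-4-one | CC(=O)CC1=CC(=O)OC(C)(C)O1 | intermediate
8 | dilithium dianion of 7 (bis-enolate, formed in the flask) | [Li+].[Li+].C=C([O-])C=C1C=C([O-])OC(C)(C)O1 | intermediate
9 | 2,2-dimethyl-6-{2,4-dioxo-6-[4-(triisopropylsilyloxy)phenyl]hexyl}-4H-1,3-dioxin-4-one | CC1(C)OC(=CC(=O)O1)CC(=O)CC(=O)CCc1ccc(O[Si](C(C)C)(C(C)C)C(C)C)cc1 | intermediate
10 | 5-hydroxy-2,2-dimethyl-5-{2-[4-(triisopropylsilyloxy)phenyl]ethyl}-5,6-dihydro-4aH-1,3-benzodioxine-4,7-dione (cyclic aldol, diastereomer mixture, formed in the flask) | CC1(C)OC2=CC(=O)CC(O)(CCc3ccc(O[Si](C(C)C)(C(C)C)C(C)C)cc3)C2C(=O)O1 | intermediate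
11 | 7-hydroxy-2,2-dimethyl-5-{2-[4-(triisopropylsilyloxy)phenyl]ethyl}-4H-1,3-benzodioxin-4-one | CC1(C)Oc2cc(O)cc(CCc3ccc(O[Si](C(C)C)(C(C)C)C(C)C)cc3)c2C(=O)O1 | intermediate
12 | 1-bromo-3-methylbut-2-ene (prenyl bromide) | CC(C)=CCBr | starting material
13 | 2,2-dimethyl-7-(3-methylbut-2-enyloxy)-5-{2-[4-(triisopropylsilyloxy)phenyl]ethyl}-4H-1,3-benzodioxin-4-one | CC(C)=CCOc1cc(CCc2ccc(O[Si](C(C)C)(C(C)C)C(C)C)cc2)c2C(=O)OC(C)(C)Oc2c1 | intermediate
14 | 4-(diisobutylalumanyloxy)-2,2-dimethyl-7-(3-methylbut-2-enyloxy)-5-{2-[4-(triisopropylsilyloxy)phenyl]ethyl}-4H-1,3-benzodioxine (racemic, formed in the flask) | CC(C)C[Al](CC(C)C)OC1OC(C)(C)Oc2cc(OCC=C(C)C)cc(CCc3ccc(O[Si](C(C)C)(C(C)C)C(C)C)cc3)c12 | intermediate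
15 | 2-hydroxy-4-(3-methylbut-2-enyloxy)-6-{2-[4-(triisopropylsilyloxy)phenyl]ethyl}benzaldehyde | CC(C)=CCOc1cc(O)c(C=O)c(CCc2ccc(O[Si](C(C)C)(C(C)C)C(C)C)cc2)c1 | intermediate
16 | 2-methylprop-1-enylmagnesium bromide | CC(C)=C[Mg]Br | starting material
17 | 2-(1-hydroxy-3-methylbut-2-enyl)-5-(3-methylbut-2-enyloxy)-3-{2-[4-(triisopropylsilyloxy)phenyl]ethyl}phenol (racemic, carried on crude) | CC(C)=CCOc1cc(O)c(C(O)C=C(C)C)c(CCc2ccc(O[Si](C(C)C)(C(C)C)C(C)C)cc2)c1 | intermediate
18 | (6Z)-6-(3-methylbut-2-enylidene)-3-(3-methylbut-2-enyloxy)-5-{2-[4-(triisopropylsilyloxy)phenyl]ethyl}cyclohexa-2,4-dien-1-one (o-quinone methide, formed in the flask) | CC(C)=C/C=C1\C(=O)C=C(OCC=C(C)C)C=C1CCc1ccc(O[Si](C(C)C)(C(C)C)C(C)C)cc1 | intermediate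
19 | triisopropyl(4-{2-[2,2-dimethyl-7-(3-methylbut-2-enyloxy)-2H-chromen-5-yl]ethyl}phenoxy)silane | CC(C)=CCOc1cc(CCc2ccc(O[Si](C(C)C)(C(C)C)C(C)C)cc2)c2c(c1)OC(C)(C)C=C2 | intermediate
20 | 4-{2-[2,2-dimethyl-7-(3-methylbut-2-enyloxy)-2H-chromen-5-yl]ethyl}phenol | CC(C)=CCOc1cc(CCc2ccc(O)cc2)c2c(c1)OC(C)(C)C=C2 | target

**Step count**
Total steps: 9, with the telescoped step 8 counted once.
Longest linear sequence: 8 steps (1 → 2 → 3 → 9 → 11 → 13 → 15 → 19 → 20). The branch 4 + 5 → 7 joins at step 4.

**Steps most likely to fail**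

Step 4. Proton exchange between dianion 8 and the α-methylene of amide 3 could compete with addition. Addition could also be sluggish at the low temperature that the dianion tolerates. The sensitive product could cyclise prematurely during work-up or on silica.
The fallback replaces acylation by aldol addition and oxidation. It sets out from 3 and 7. Reduction of 3 with iBu2AlH (THF, −78 °C) should give 3-[4-(triisopropylsilyloxy)phenyl]propanal F1. Dianion 8, generated from 7 as before, adds to this far more electrophilic and non-chelating partner at −78 °C. This gives racemic 6-{4-hydroxy-2-oxo-6-[4-(triisopropylsilyloxy)phenyl]hexyl}-2,2-dimethyl-4H-1,3-dioxin-4-one F2. Dess–Martin periodinane in CH2Cl2 then oxidises the carbinol, and the sequence comes back to the route at 9.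

Step 5. The reaction could stall at the aldol stage without dehydration. O-cyclisation of the enolised diketone towards pyranone-type material could divert the substrate. Slow opening of the dioxinone could erode the acetonide lock.
The fallback forms the same C4a–C5 bond on an open chain after ketene capture. It sets out from 9.
- Heating 9 in toluene at 110 °C with methanol causes retro-[4+2] loss of acetone to the acylketene 9-[4-(triisopropylsilyloxy)phenyl]non-1-ene-1,3,5,7-tetraone F3.
- Methanol traps F3 as methyl 3,5,7-trioxo-9-[4-(triisopropylsilyloxy)phenyl]nonanoate F4.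
- Aldol cyclisation in pH 9.2 aqueous buffer/THF, followed by dehydration with dilute methanolic HCl, should give methyl 2,4-dihydroxy-6-{2-[4-(triisopropylsilyloxy)phenyl]ethyl}benzoate F5.
- In F5 the hydrogen bond between the 2-hydroxyl and the ester takes over the role of the acetonide. One equivalent of 12 with K2CO3 in acetone therefore alkylates only the 4-hydroxyl, giving methyl 2-hydroxy-4-(3-methylbut-2-enyloxy)-6-{2-[4-(triisopropylsilyloxy)phenyl]ethyl}benzoate F6.
- LiAlH4 in THF at 0 °C reduces the ester to 2-(hydroxymethyl)-5-(3-methylbut-2-enyloxy)-3-{2-[4-(triisopropylsilyloxy)phenyl]ethyl}phenol F7.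
- MnO2 in CH2Cl2 oxidises the benzylic alcohol, and the sequence comes back to the route at 15.

Step 8. Addition to the hindered aldehyde, which is deactivated as its magnesium phenoxide, could be slow. Intermolecular capture or oligomerisation of the o-quinone methide could compete with ring closure. The acid could also cause loss or migration of the prenyl group.
The fallback builds ring B as a lactone first and installs the gem-dimethyl group afterwards. It sets out from 15. (Triphenylphosphoranylidene)ketene, Ph3P=C=C=O, in toluene at 80 °C converts the salicylaldehyde by tandem O-acylation and intramolecular Wittig reaction into 7-(3-methylbut-2-enyloxy)-5-{2-[4-(triisopropylsilyloxy)phenyl]ethyl}-2H-chromen-2-one F8. This temperature is well below that of an aryl prenyl ether Claisen rearrangement. Double 1,2-addition of MeLi (3 equiv, THF, −78 → 0 °C) opens the lactone to 2-[(1Z)-3-hydroxy-3-methylbut-1-enyl]-5-(3-methylbut-2-enyloxy)-3-{2-[4-(triisopropylsilyloxy)phenyl]ethyl}phenol F9. The Z geometry of F9 is inherited from the ring. Brief exposure to PPTS or silica gel in CH2Cl2 closes the tertiary allylic alcohol onto the phenol, which is the classical conversion of a coumarin to a 2,2-dimethylchromene, and the sequence comes back to the route at 19.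

**Further compounds**
F1 | step 4 | 3-[4-(triisopropylsilyloxy)phenyl]propanal | O=CCCc1ccc(O[Si](C(C)C)(C(C)C)C(C)C)cc1
F2 | step 4 | 6-{4-hydroxy-2-oxo-6-[4-(triisopropylsilyloxy)phenyl]hexyl}-2,2-dimethyl-4H-1,3-dioxin-4-one (racemic) | CC1(C)OC(=CC(=O)O1)CC(=O)CC(O)CCc1ccc(O[Si](C(C)C)(C(C)C)C(C)C)cc1
F3 | step 5 | 9-[4-(triisopropylsilyloxy)phenyl]non-1-ene-1,3,5,7-tetraone | O=C=CC(=O)CC(=O)CC(=O)CCc1ccc(O[Si](C(C)C)(C(C)C)C(C)C)cc1
F4 | step 5 | methyl 3,5,7-trioxo-9-[4-(triisopropylsilyloxy)phenyl]nonanoate | COC(=O)CC(=O)CC(=O)CC(=O)CCc1ccc(O[Si](C(C)C)(C(C)C)C(C)C)cc1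
F5 | step 5 | methyl 2,4-dihydroxy-6-{2-[4-(triisopropylsilyloxy)phenyl]ethyl}benzoate | COC(=O)c1c(O)cc(O)cc1CCc1ccc(O[Si](C(C)C)(C(C)C)C(C)C)cc1
F6 | step 5 | methyl 2-hydroxy-4-(3-methylbut-2-enyloxy)-6-{2-[4-(triisopropylsilyloxy)phenyl]ethyl}benzoate | COC(=O)c1c(O)cc(OCC=C(C)C)cc1CCc1ccc(O[Si](C(C)C)(C(C)C)C(C)C)cc1
F7 | step 5 | 2-(hydroxymethyl)-5-(3-methylbut-2-enyloxy)-3-{2-[4-(triisopropylsilyloxy)phenyl]ethyl}phenol | CC(C)=CCOc1cc(O)c(CO)c(CCc2ccc(O[Si](C(C)C)(C(C)C)C(C)C)cc2)c1
F8 | step 8 | 7-(3-methylbut-2-enyloxy)-5-{2-[4-(triisopropylsilyloxy)phenyl]ethyl}-2H-chromen-2-one | CC(C)=CCOc1cc(CCc2ccc(O[Si](C(C)C)(C(C)C)C(C)C)cc2)c2C=CC(=O)Oc2c1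
F9 | step 8 | 2-[(1Z)-3-hydroxy-3-methylbut-1-enyl]-5-(3-methylbut-2-enyloxy)-3-{2-[4-(triisopropylsilyloxy)phenyl]ethyl}phenol | CC(C)=CCOc1cc(O)c(/C=C\C(C)(C)O)c(CCc2ccc(O[Si](C(C)C)(C(C)C)C(C)C)cc2)c1
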